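**Retrosynthetic overview**

1. Target 22 ⇐ tricyclic hydroxy enone 21 by hydroxyl-directed reduction of the C2 ketone (last step).
2. Five-membered ring (C7–C16, formed last): transannular attack of the enone γ-carbon C16 (as a silyl dienol ether) on a C7 allyl cation made by ene-chlorination of C7=C8, the laboratory equivalent of the oxidative C16–C7 coupling.
3. Six-membered ring (C4–C16, formed second): transannular epoxide-opening cation–olefin cyclisation of a cembrene-A-type epoxy ketone, isopropenyl C16 onto C4, which gives the 3-hydroxy-1(15)-en-2-one directly.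
4. Fourteen-membered ring (C1–C2, formed first): intramolecular allylchromium addition to a C2 epoxy aldehyde, creating the isopropenyl group as in the geranylgeranyl → cembrene A closure.
5. Acyclic C20 chain: enal from (2S,3S)-epoxygeraniol plus (R)-citronellyl zinc (C9–C10 bond, C9 set by ligand control).

Assumption: atoms carry trinervitane numbers (C1–C20) throughout, also in the acyclic and macrocyclic precursors; the target is read as trinervita-1(15),8(19)-diene-2,3,9-triol 9-acetate with the configuration of the given SMILES.

**Route**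

Step 1
Reactants: 1 geraniol
Product: 2 (2S,3S)-2,3-epoxygeraniol
Conditions: Ti(OiPr)4 (5 mol%), L-(+)-diethyl tartrate (6 mol%), t-BuOOH, 4 Å MS, CH2Cl2, −20 °C
Reagents that add atoms: tert-butyl hydroperoxide, CC(C)(C)OO
Why: Katsuki–Sharpless asymmetric epoxidation of the allylic alcohol; the L-tartrate catalyst gives the (2S,3S) trans-epoxide, which fixes C3 (retained) and C4 (later inverted by C–C bond formation) of the target.

Step 2
Reactants: 2 (2S,3S)-2,3-epoxygeraniol
Product: 4 (2E)-5-[(2S,3S)-3-(hydroxymethyl)-2-methyloxiran-2-yl]-2-methylpent-2-enal, via allylic alcohol 3 (not isolated)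
Conditions: SeO2 (0.3 equiv), t-BuOOH, CH2Cl2, rt; then MnO2, CH2Cl2, rt
Reagents that add atoms: selenium dioxide, O=[Se]=O (delivers the oxygen; regenerated by tert-butyl hydroperoxide, CC(C)(C)OO)
Why: Sharpless SeO2/t-BuOOH allylic oxidation (ene reaction then [2,3] shift) attacks the E-methyl of the only alkene, and MnO2 oxidises only the new allylic alcohol, leaving the epoxy alcohol untouched.

Step 3
Reactants: 4 hydroxy enal
Product: 5 triethylsilyl ether of 4
Conditions: Et3SiCl, imidazole, CH2Cl2, 0 °C
Reagents that add atoms: chlorotriethylsilane, CC[Si](Cl)(CC)CC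
Why: Standard silylation of the primary alcohol, which masks the hydroxyl for the organozinc step and allows a later direct oxidation.

Step 4
Reactants: 5 silyl ether enal; 6 (R)-citronellyl bromide
Product: 10 acyclic C20 acetate (C2 OSiEt3, 3,4-epoxide, 7E-ene, 9S-OAc, 12R-methyl, prenyl end C1=C15), via Grignard reagent 7 (not isolated), via dialkylzinc 8 (not isolated), via zinc alkoxide 9 (not isolated)
Conditions: 6, Mg, Et2O; ZnCl2 (0.5 equiv), then 1,4-dioxane, filter; (−)-MIB (5 mol%), 5, toluene, 0 °C; then Ac2O, DMAP, rt
Reagents that add atoms: acetic anhydride, CC(=O)OC(C)=O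
Why: Amino-alcohol-catalysed enantioselective dialkylzinc addition (Noyori/Nugent type) to the α-methyl enal, with (−)-MIB delivering the alkyl group to the Si face to give the 9S carbinol, which is acetylated in the same flask; C12 comes unchanged from the citronellyl chiral pool.

Step 5
Reactants: 10 acyclic C20 acetate
Product: 11 secondary allylic chloride (C1–Cl, C15=C16 isopropenyl; C1 epimers)
Conditions: NCS (1.1 equiv), PhSeCl (5 mol%), CH2Cl2, rt
Reagents that add atoms: N-chlorosuccinimide, O=C1CCC(=O)N1Cl
Why: Sharpless–Hori ene-type allylic chlorination; the prenyl terminus is the only electron-rich alkene, because C7=C8 is deactivated by the acetate on C9, and the C1 configuration is irrelevant since it is lost in step 7.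

Step 6
Reactants: 11 allylic chloride silyl ether
Product: 12 epoxy aldehyde (C2 aldehyde)
Conditions: (COCl)2, DMSO, CH2Cl2, −78 to −30 °C; Et3N
Reagents that add atoms: none
Why: Swern oxidation acting directly on the primary triethylsilyl ether (the activated sulfonium cleaves the Si–O bond), which gives the aldehyde without a separate deprotection and leaves epoxide, acetate and allylic chloride intact.

Step 7
Reactants: 12 epoxy aldehyde
Product: 14 macrocyclic epoxy alcohol (14-membered ring; C1 isopropenyl, C2 OH, 3,4-epoxide, 7E-ene, 9S-OAc; C1/C2 epimer mixture), via allylchromium species 13 (not isolated)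
Conditions: CrCl2 (6 equiv), LiI (cat.), THF, 0.003 M, slow addition, rt
Reagents that add atoms: none
Why: Nozaki–Hiyama allylation used as a macrocyclisation; the allylchromium reagent adds through its more substituted γ-carbon C1 to the aldehyde, closing the C1–C2 bond and generating the isopropenyl group as in the cembrene A ring closure, and both new stereocentres are erased later (C2 in step 8, C1 in step 9).

Step 8
Reactants: 14 macrocyclic epoxy alcohol
Product: 15 macrocyclic α,β-epoxy ketone (C2 ketone; C1 epimers), used crude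
Conditions: Dess–Martin periodinane, CH2Cl2, 0 °C
Reagents that add atoms: none
Why: Dess–Martin oxidation of the secondary alcohol under near-neutral conditions, which keeps the epoxide and the β,γ-unsaturated isopropenyl group in place.

Step 9
Reactants: 15 macrocyclic epoxy ketone
Product: 17 bicyclic hydroxy enone (six-membered ring C1–C2–C3–C4–C16–C15; 3-OH, 1(15)-en-2-one, 7E-ene, 9S-OAc), via exocyclic-alkene isomer 16 (not isolated)
Conditions: MeAlCl2 (2 equiv), CH2Cl2, −78 °C; then DBU (0.2 equiv), 0 °C
Reagents that add atoms: none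
Why: Proposed new method: MeAlCl2 chelates the ketone and epoxide oxygens and ionises the tertiary C4–O bond while the isopropenyl terminus C16 attacks C4 anti to the leaving oxygen through a six-membered transition state (inversion at C4 gives the quaternary centre, C3 keeps its oxygen), and the C15 cation loses a proton with DBU moving any β,γ-alkene into conjugation; the closest known reactions are MeAlCl2-promoted epoxide-initiated cation–olefin cyclisations and transannular cyclisations of cembranoid epoxides, and the main competitor is the 1,2-acyl shift of epoxy ketones.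

Step 10
Reactants: 17 bicyclic hydroxy enone
Product: 18 C7 allylic chloride (C7–Cl, C8=C19 exocyclic methylene; C7 epimers)
Conditions: NCS (1.2 equiv), PhSeCl (10 mol%), CH2Cl2, rt
Reagents that add atoms: N-chlorosuccinimide, O=C1CCC(=O)N1Cl
Why: Ene-type allylic chlorination again; C7=C8 is now the only non-conjugated alkene, chlorine ends on the less substituted carbon C7 and the proton is lost from the C19 methyl rather than from the acetoxy-bearing C9, which installs the exocyclic methylene.

Step 11
Reactants: 18 C7 allylic chloride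
Product: 21 tricyclic hydroxy enone (five-membered ring closed by the C7–C16 bond), via bis-silyl dienol ether 19 (not isolated), via silyl ether 20 (not isolated)
Conditions: Me3SiOTf (2.5 equiv), Et3N, CH2Cl2, 0 °C; AgOTf, −40 to 0 °C; aq. citric acid
Reagents that add atoms: none
Why: Vinylogous Mukaiyama-type SN1 alkylation: silver removes chloride to give the C7–C8–C19 allyl cation (both C7 epimers converge), which is attacked by the γ-carbon C16 of the extended silyl dienol ether; the five-membered ring can only be cis-fused on the face carrying C5, and the C8–C14 tether fixes C7, so C16 and C7 follow from C4.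

Step 12
Reactants: 21 tricyclic hydroxy enone
Product: 22 target
Conditions: Me4NBH(OAc)3, MeCN/AcOH, −30 °C
Reagents that add atoms: none
Why: Hydroxyl-directed reduction (Saksena–Evans type): the C3 hydroxyl binds the borohydride and delivers hydride to the same face of C2, which gives the trans-2,3-diol; the acetate and both alkenes are untouched.

**Compound list**

1 | geraniol, (2E)-3,7-dimethylocta-2,6-dien-1-ol | CC(C)=CCC/C(C)=C/CO | starting material
2 | (2S,3S)-2,3-epoxygeraniol | OC[C@@H]1O[C@@]1(C)CCC=C(C)C | intermediate
3 | (2S,3S,6E)-2,3-epoxy-3,7-dimethyloct-6-ene-1,8-diol | OC[C@@H]1O[C@@]1(C)CC/C=C(\C)CO | intermediate (not isolated)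
4 | (2E)-5-[(2S,3S)-3-(hydroxymethyl)-2-methyloxiran-2-yl]-2-methylpent-2-enal | OC[C@@H]1O[C@@]1(C)CC/C=C(\C)C=O | intermediate
5 | triethylsilyl ether of 4 | CC[Si](CC)(CC)OC[C@@H]1O[C@@]1(C)CC/C=C(\C)C=O | intermediate
6 | (R)-citronellyl bromide, (6R)-8-bromo-2,6-dimethyloct-2-ene | BrCC[C@H](C)CCC=C(C)C | starting material
7 | (R)-citronellylmagnesium bromide | Br[Mg]CC[C@H](C)CCC=C(C)C | intermediate (not isolated)
8 | bis[(R)-citronellyl]zinc | CC(C)=CCC[C@@H](C)CC[Zn]CC[C@H](C)CCC=C(C)C | intermediate (not isolated)
9 | citronellylzinc alkoxide of the (9S)-carbinol formed from 5 | CC[Si](CC)(CC)OC[C@@H]1O[C@@]1(C)CC/C=C(\C)[C@@H](O[Zn]CC[C@H](C)CCC=C(C)C)CC[C@H](C)CCC=C(C)C | intermediate (not isolated)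
10 | (2S,3S,6E,8S,11R)-8-acetoxy-2,3-epoxy-3,7,11,15-tetramethylhexadeca-6,14-dien-1-yl triethylsilyl ether (chain numbering; trinervitane C9 acetate, C12 methyl) | CC[Si](CC)(CC)OC[C@@H]1O[C@@]1(C)CC/C=C(\C)[C@@H](OC(C)=O)CC[C@H](C)CCC=C(C)C | intermediate
11 | allylic chloride of 10: C1–Cl, C15=C16 isopropenyl end, C1 epimers; other centres as in 10 | CC[Si](CC)(CC)OC[C@@H]1O[C@@]1(C)CC/C=C(\C)[C@@H](OC(C)=O)CC[C@H](C)CCC(Cl)C(C)=C | intermediate
12 | epoxy aldehyde: C2 aldehyde, 3,4-epoxide as in 2, 9-acetate as in 10, C12 as in 6, C1 chloride | O=C[C@@H]1O[C@@]1(C)CC/C=C(\C)[C@@H](OC(C)=O)CC[C@H](C)CCC(Cl)C(C)=C | intermediate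
13 | allylchromium dichloride derived from 12 (Cr on C16, C1=C15 alkene) | O=C[C@@H]1O[C@@]1(C)CC/C=C(\C)[C@@H](OC(C)=O)CC[C@H](C)CCC=C(C)C[Cr](Cl)Cl | intermediate (not isolated)
14 | macrocyclic epoxy alcohol: 14-membered ring C1–C14, C1 isopropenyl, C2 OH, 3,4-epoxide as in 2, 7E-ene, 9S-acetate, 12-methyl as in 6; C1/C2 epimers | OC1[C@@H]2O[C@@]2(C)CC/C=C(\C)[C@@H](OC(C)=O)CC[C@H](C)CCC1C(C)=C | intermediate
15 | macrocyclic α,β-epoxy ketone: C2 ketone of 14, C1 epimers | O=C1[C@@H]2O[C@@]2(C)CC/C=C(\C)[C@@H](OC(C)=O)CC[C@H](C)CCC1C(C)=C | intermediate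
16 | bicyclic β,γ-unsaturated hydroxy ketone with exocyclic C15=C17 methylene | O=C1[C@H](O)[C@@]2(C)CC/C=C(\C)[C@@H](OC(C)=O)CC[C@H](C)CCC1C(=C)C2 | intermediate (not isolated)
17 | bicyclic hydroxy enone: 9-acetoxy-3-hydroxy-7,16-secotrinervita-1(15),7E-dien-2-one, configuration as in the SMILES | O=C1[C@H](O)[C@@]2(C)CC/C=C(\C)[C@@H](OC(C)=O)CC[C@H](C)CCC1=C(C)C2 | intermediate
18 | C7 allylic chloride: 9-acetoxy-7-chloro-3-hydroxy-7,16-secotrinervita-1(15),8(19)-dien-2-one, C7 epimers | O=C1[C@H](O)[C@@]2(C)CCC(Cl)C(=C)[C@@H](OC(C)=O)CC[C@H](C)CCC1=C(C)C2 | intermediate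
19 | bis(trimethylsilyl) derivative of 18: 3-OSiMe3 and 2-silyloxy-1,15(16)-diene | C[Si](C)(C)OC1=C2CC[C@@H](C)CC[C@H](OC(C)=O)C(=C)C(Cl)CC[C@@](C)(C=C2C)[C@H]1O[Si](C)(C)C | intermediate (not isolated)
20 | 3-O-trimethylsilyl ether of 21 | C=C1[C@@H](OC(C)=O)CC[C@H](C)CCC2=C(C)[C@@H]3[C@H]1CC[C@]3(C)[C@@H](O[Si](C)(C)C)C2=O | intermediate (not isolated)
21 | tricyclic hydroxy enone: 9-acetoxy-3-hydroxytrinervita-1(15),8(19)-dien-2-one | C=C1[C@@H](OC(C)=O)CC[C@H](C)CCC2=C(C)[C@@H]3[C@H]1CC[C@]3(C)[C@@H](O)C2=O | intermediate
22 | target, trinervita-1(15),8(19)-diene-2,3,9-triol 9-acetate (trans-2,3-diol) | C=C1[C@@H](OC(C)=O)CC[C@H](C)CCC2=C(C)[C@@H]3[C@H]1CC[C@]3(C)[C@@H](O)[C@@H]2O | target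

**Totals and risks**

Total step count: 12. Longest linear sequence: 12 steps (1 → 22); (R)-citronellyl bromide 6 enters in step 4 with no prior steps.

The three steps most likely to fail are steps 9, 11 and 10.

Step 9 may lose to the 1,2-acyl shift of the epoxy ketone, or to conjugation of the isopropenyl group before cyclisation. The fallback sets out from macrocyclic alcohol 14, leaving out step 8. Et2AlCl (CH2Cl2, −78 °C) turns the C2 hydroxyl into an aluminium alkoxide that delivers the Lewis acid to the epoxide. Epoxy alcohols of this kind open at the distal carbon, here C4, and no acyl group is present to migrate, so the same C16–C4 bond forms and gives the bicyclic diol F1. TEMPO (cat.)/PhI(OAc)2 then oxidises the less hindered C2 carbinol (the C3 carbinol is neopentyl), and DBU conjugates the alkene. The fallback comes back to the route at 17.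

Step 10 may be slow or unselective because the C7=C8 alkene is deactivated by the neighbouring acetate. The fallback sets out from 17 and replaces electrophilic chlorine by singlet oxygen. A Schenck ene reaction (O2, tetraphenylporphyrin, visible light, CH2Cl2, 0 °C) puts oxygen on C7 and takes hydrogen from the C19 methyl geminal to the bulky C9 substituent; the enone is inert. This gives the C7 hydroperoxide F2, which PPh3 reduces to the allylic alcohol F3. Corey–Kim chlorination (NCS, Me2S, CH2Cl2, −20 °C), selective for the allylic hydroxyl over the hindered C3 hydroxyl, then gives the chloride. The fallback comes back at 18.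

Step 11 may fail through the wrong dienol ether regiochemistry (C17 instead of C16) or through capture of the allyl cation by the C9 acetate. The fallback sets out from 18, forms 19 as before, and swaps the silver-induced ionisation for a Tsuji–Trost alkylation: Pd(PPh3)4 (5 mol%) and tetrabutylammonium difluorotriphenylsilicate in THF at 0 °C. Zerovalent palladium converts either C7 epimer into the same η3-allyl complex without a free cation, fluoride releases the dienolate, and ring size (five against seven) directs C16 to C7. No new compound arises (F0), and the fallback comes back at 21 after work-up.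

Further compounds
F1 | step 9 | bicyclic 2,3-diol with exocyclic C15=C17 methylene (9-acetoxy-7,16-secotrinervita-7E,15(17)-diene-2,3-diol; C1/C2 epimers) | OC1[C@H](O)[C@@]2(C)CC/C=C(\C)[C@@H](OC(C)=O)CC[C@H](C)CCC1C(=C)C2
F2 | step 10 | 9-acetoxy-7-hydroperoxy-3-hydroxy-7,16-secotrinervita-1(15),8(19)-dien-2-one (C7 epimers) | O=C1[C@H](O)[C@@]2(C)CCC(OO)C(=C)[C@@H](OC(C)=O)CC[C@H](C)CCC1=C(C)C2
F3 | step 10 | 9-acetoxy-3,7-dihydroxy-7,16-secotrinervita-1(15),8(19)-dien-2-one (C7 epimers) | O=C1[C@H](O)[C@@]2(C)CCC(O)C(=C)[C@@H](OC(C)=O)CC[C@H](C)CCC1=C(C)C2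
F0 | step 11 | none | none
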